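**Plan**

1. Numbering used throughout: ring C1 (C–CH3, epoxide), C2 (epoxide CH), C3 (CH2), C4 (bears C7), C5 and C6 (angelate carbons); chain C7 (=CH2), C8 (angelate carbon), C9, C10–C11 (side-chain epoxide).
2. Enabling feature: the epoxide oxygen on C1 and carbon C7 on C4 are 1,4-cis on the cyclohexane ring, so they can be the two ends of an O–C(=O) bridge. The ring is thus a masked 2-oxabicyclo[2.2.2]octene, the Diels–Alder adduct of a 2-pyrone. The retrosynthesis cuts C3–C4 and C1–C2 (cycloaddition), then C7–C8, the three ester C–O bonds and the C10–C11 epoxide.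
3. Forward: 4-methoxy-6-methyl-2-pyrone and ethyl vinyl ketone give the bridged lactone (cyclohexene ring formed; C1, C2, C4 set). The enol ether is turned into C6–OH and then C5–OH on the bicycle. Baeyer–Villiger oxidation converts the acyl helper into the C2 oxygen. Lactone opening frees the C1 oxygen, which closes the ring epoxide by displacing a C2 mesylate.
4. C7 amide → methyl ketone → alkenyl triflate → NiCl2/CrCl2-mediated coupling with 4-methylpent-3-enal (C7–C8). The C8 hydroxyl is then angeloylated, the ring diol is desilylated and bis-angeloylated, and the prenyl alkene is epoxidised last.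
5. Stereochemistry: absolute configuration from the amine-catalysed cycloaddition (C1, C4; C2 by the endo rule). C6 and C5 are relayed by the bicycle (oxidant from the lactone face, hydroxyl-directed hydride). The ring epoxide arises by SN2 inversion at C2. C8 is set by a chiral ligand on chromium and C10 by the D-fructose-derived ketone.

Key step: step 1

Assumption: the sense of induction of the amine catalyst (step 1) and of the sulfonamide ligand (step 11) on these substrates is taken by analogy with simpler cases, the mirror-image catalyst or ligand being used if a first run showed the opposite sense; angelic anhydride is taken as a purchasable compound.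

**Route**

Step 1
Reactants: 1 4-methoxy-6-methyl-2H-pyran-2-one; 2 pent-1-en-3-one (ethyl vinyl ketone)
Product: 3 (1R,4R,7R)-5-methoxy-1-methyl-7-propanoyl-2-oxabicyclo[2.2.2]oct-5-en-3-one (bridged lactone from C1–O to C7 on C4; propanoyl on C2 endo)
Conditions: (2S,5S)-5-benzyl-3-methyl-2-(5-methylfuran-2-yl)imidazolidin-4-one·HClO4 (20 mol %), 2 (3 equiv), CH2Cl2 containing 1 equiv H2O, −20 → 4 °C
Reagents that add atoms: none
Why: Proposed new method: 2 condenses with the imidazolidinone to a chiral α,β-unsaturated iminium ion whose low LUMO is attacked by the diene of pyrone 1 (future C1=C6–C5=C4, polarised by the ring oxygen on C1 and the methoxy group on C5 so that C4 is the nucleophilic end) in a concerted but asynchronous [4+2] cycloaddition in which C3–C4 leads and C1–C2 follows, and hydrolysis of the product iminium ion releases 3 and the amine. The closest known reaction types are the imidazolidinone-catalysed Diels–Alder reaction of simple vinyl ketones with acyclic alkoxy dienes and the amine-catalysed Diels–Alder reaction of 3-hydroxy-2-pyrones with enones, and a 4-alkoxy-2-pyrone without the 3-hydroxyl has not been shown in either, hence the label. The cyclohexene ring C1–C6 is closed by the [4+2] cycloaddition itself (suprafacial on both partners), and the O–C(=O) unit of the pyrone thereby becomes the two-atom bridge of the 2-oxabicyclo[2.2.2]octene without a separate closure. C1 and C4 are set together and are cis by necessity because the dienophile adds to one face of the flat pyrone, that face being selected by the benzyl-shielded iminium ion (catalyst control of absolute configuration), and C2 is set by the endo rule, the acyl group lying under the diene and ending syn to the new C5=C6 bond. The step needs the regiochemistry in which the acyl-bearing carbon bonds to the methyl-bearing C1 (secured by the matched donor effects of both oxygens at C4 and the polarised iminium ion), cycloaddition faster than proton loss from a C4-alkylated cationic intermediate (favoured by the intramolecular second bond formation, low temperature and a non-basic counter-ion), and survival of the enol ether (near-absence of free acid and water).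

Step 2
Reactants: 3 bridged enol ether lactone
Product: 5 α-hydroxy ketone (bridged lactone; C5 ketone; C6–OH syn to the lactone bridge; C2 propanoyl unchanged), via methoxy epoxide 4 (not isolated)
Conditions: dimethyldioxirane (1.1 equiv, acetone solution), CH2Cl2, −40 °C; then H2O, silica gel, 0 °C
Reagents that add atoms: dimethyldioxirane, CC1(C)OO1; water, O
Why: Epoxidation of the electron-rich enol ether by the neutral dioxirane (Rubottom-type oxidation) is far faster than any reaction of the ketone or lactone and should occur on the alkene face turned to the flat lactone bridge, because the other face is covered by the endo propanoyl group on C2, so that mild hydrolysis of the methoxy epoxide leaves the C6 hydroxyl syn to the bridge (cis to the C1 oxygen) and a ketone at C5.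

Step 3
Reactants: 5 α-hydroxy ketone
Product: 6 trans-5,6-diol (bridged lactone; C6–OH syn and C5–OH anti to the lactone bridge; C2 propanoyl endo)
Conditions: Me4NBH(OAc)3 (4 equiv), AcOH/MeCN 1:1, −20 °C
Reagents that add atoms: none
Why: In this hydroxyl-directed reduction (Saksena–Evans type) the C6 hydroxyl binds boron and delivers hydride to the same face of the neighbouring C5 ketone, which should give the trans-diol with C5–OH anti to the lactone bridge, while the ethyl ketone (no neighbouring hydroxyl) and the lactone are not reduced by this mild reagent.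

Step 4
Reactants: 6 trans-diol ethyl ketone
Product: 7 C2 propanoate (as 6 but with propanoyloxy in place of propanoyl on C2; same configuration)
Conditions: mCPBA (3 equiv), Na2HPO4, CH2Cl2, 25 °C
Reagents that add atoms: 3-chloroperbenzoic acid, OOC(=O)c1cccc(Cl)c1
Why: In the Baeyer–Villiger oxidation the secondary carbon C2 migrates in preference to the primary ethyl group and with retention of configuration, so the acyl helper becomes the C2 oxygen, still anti to the lactone bridge and therefore trans to the C1 oxygen.

Step 5
Reactants: 7 diol propanoate
Product: 8 bis(triethylsilyl) ether of 7 (C5–OSiEt3 and C6–OSiEt3)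
Conditions: Et3SiOTf (3 equiv), 2,6-lutidine (5 equiv), CH2Cl2, 0 °C → rt
Reagents that add atoms: triethylsilyl trifluoromethanesulfonate, CC[Si](CC)(CC)OS(=O)(=O)C(F)(F)F
Why: Silylation of hindered secondary alcohols with a silyl triflate and a hindered base is standard, and placing it after the Baeyer–Villiger step means no enolisable ketone is present and the C2 ester remains the only acyl-protected oxygen.

Step 6
Reactants: 8 bis-silyl ether lactone propanoate
Product: 9 Weinreb amide diol (C7 N-methoxy-N-methylamide on C4; tertiary C1–OH cis to C7; C2–OH trans to C1–OH; C5–OSiEt3 trans to C7; C6–OSiEt3 cis to C1–OH)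
Conditions: MeNH(OMe)·HCl (6 equiv), iPrMgCl (12 equiv), THF, −20 → 0 °C
Reagents that add atoms: N,O-dimethylhydroxylamine hydrochloride, CNOC.Cl
Why: The magnesium amide aminolyses both ester functions (Weinreb amide formation), opening the strained bridged lactone at C7 to free the tertiary C1 hydroxyl and cleaving the propanoate to the C2 hydroxyl, without change at any stereocenter because this weakly basic reagent does not epimerise C4.

Step 7
Reactants: 9 Weinreb amide diol
Product: 11 epoxy Weinreb amide (1,2-epoxide cis to C7 and to the C6 oxygen; ring configuration as in 23), via C2 mesylate 10 (not isolated)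
Conditions: MsCl (1.5 equiv), Et3N (3 equiv), CH2Cl2, 0 °C; then DBU (3 equiv), rt
Reagents that add atoms: none
Why: Only the secondary C2 hydroxyl is sulfonylated, and the tertiary C1 alkoxide then displaces the trans mesylate from the rear (intramolecular Williamson reaction through the chair with both groups axial), which inverts C2 and places the epoxide oxygen on the face of C7 and of the C6 oxygen as in the target.

Step 8
Reactants: 11 epoxy Weinreb amide
Product: 12 methyl ketone (acetyl group on C4; ring as in 11)
Conditions: MeLi (1.5 equiv), THF, −78 °C; NH4Cl quench at −78 °C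
Reagents that add atoms: methyllithium, [Li]C
Why: Addition of methyllithium to the Weinreb amide stops at the chelated tetrahedral intermediate and gives the methyl ketone on work-up, and at −78 °C the trisubstituted epoxide and the silyl ethers are not attacked and C4 is not deprotonated.

Step 9
Reactants: 12 methyl ketone
Product: 13 alkenyl triflate (C7(=CH2)–OSO2CF3 on C4; ring as in 11)
Conditions: KN(SiMe3)2 (1.2 equiv) added to 12 and PhNTf2 (1.3 equiv), THF, −78 °C
Reagents that add atoms: N-phenylbis(trifluoromethanesulfonimide), O=S(=O)(N(c1ccccc1)S(=O)(=O)C(F)(F)F)C(F)(F)F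
Why: Kinetic deprotonation by the bulky amide base occurs at the methyl group and not at the hindered tertiary C4–H, and immediate O-sulfonylation of the terminal enolate gives the 1,1-disubstituted alkenyl triflate before the enolate can equilibrate to C4 and expel the C5 silyloxy group.

Step 10
Reactants: 14 4-methylpent-3-en-1-ol
Product: 15 4-methylpent-3-enal
Conditions: Dess–Martin periodinane (1.2 equiv), NaHCO3, CH2Cl2, 0 °C; filtered and used at once
Reagents that add atoms: none
Why: Dess–Martin oxidation under buffered, non-basic conditions should give the β,γ-unsaturated aldehyde without migration of the double bond into conjugation.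

Step 11
Reactants: 13 alkenyl triflate; 15 4-methylpent-3-enal (3 equiv)
Product: 16 (8S)-allylic alcohol (C7(=CH2)–C8H(OH)–CH2–CH=C(CH3)2 on C4; ring as in 11)
Conditions: CrCl2 (4 equiv), NiCl2 (0.1 equiv), (R)-N-[2-(4-isopropyl-4,5-dihydro-1,3-oxazol-2-yl)-6-methylphenyl]methanesulfonamide (4.4 equiv), Et3N (4.4 equiv), THF, rt
Reagents that add atoms: none
Why: In this Nozaki–Hiyama–Kishi reaction the alkenyl triflate adds oxidatively to zerovalent nickel, is passed on to chromium and adds to the aldehyde in the presence of the epoxide and silyl ethers, forming the C7–C8 bond and the 1,1-disubstituted alkene in one step, and the new stereocenter C8 is set by the chiral sulfonamide ligand on chromium (reagent control) because the ring stereocenters are too remote to help.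

Step 12
Reactants: 16 (8S)-allylic alcohol; 17 angelic acid, (Z)-2-methylbut-2-enoic acid (3 equiv)
Product: 19 C8 angelate bis(triethylsilyl) ether (angeloyloxy on C8; C5–OSiEt3 and C6–OSiEt3; ring as in 11), via mixed anhydride 18 (not isolated)
Conditions: 17, 2,4,6-trichlorobenzoyl chloride (3 equiv), Et3N (3.5 equiv), toluene, rt, 2 h; then 16, 60 °C
Reagents that add atoms: none
Why: Acylation of the only free hydroxyl with the preformed mixed anhydride of angelic acid (Yamaguchi-type esterification run without a nucleophilic amine catalyst) should give the allylic angelate without isomerisation of the (Z)-2-methylbut-2-enoyl group to the (E) isomer, and C8 keeps its configuration because its C–O bond is not broken.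

Step 13
Reactants: 19 C8 angelate bis(triethylsilyl) ether
Product: 20 C8 angelate 5,6-diol (C5–OH and C6–OH free; ring epoxide, both alkenes and the C8 ester intact)
Conditions: Bu4NF (4 equiv), AcOH (4 equiv), THF, 0 °C → rt
Reagents that add atoms: none
Why: Fluoride buffered with acetic acid cleaves both triethylsilyl ethers (fluoride desilylation) under near-neutral conditions in which the ring epoxide is not opened and the C8 angelate neither migrates nor isomerises.

Step 14
Reactants: 20 C8 angelate 5,6-diol; 21 angelic anhydride, (Z)-2-methylbut-2-enoic anhydride (3 equiv)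
Product: 22 tris-angelate with the C10=C11 alkene (10,11-deoxy target)
Conditions: LiN(SiMe3)2 (2.05 equiv), THF, −40 °C; then 21, −40 → 0 °C; NH4Cl quench
Reagents that add atoms: none
Why: Both hindered ring hydroxyls are converted into lithium alkoxides and acylated at low temperature by the symmetrical anhydride (alkoxide acylation, a method suited to angelates because no nucleophilic amine catalyst is present to isomerise the (Z)-alkene), the cis relation of the C6 alkoxide to the epoxide excludes a Payne rearrangement, and no stereocenter is touched.

Step 15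
Reactants: 22 tris-angelate alkene
Product: 23 target, (1S,2R,3S,4S,6S)-4-[(3S)-4-[(2R)-3,3-dimethyloxiran-2-yl]-3-{[(2Z)-2-methylbut-2-enoyl]oxy}but-1-en-2-yl]-1-methyl-7-oxabicyclo[4.1.0]heptane-2,3-diyl bis[(2Z)-2-methylbut-2-enoate]
Conditions: 1,2:4,5-di-O-isopropylidene-β-D-erythro-2,3-hexodiulo-2,6-pyranose (D-fructose-derived ketone, 0.3 equiv), KHSO5 (as Oxone), K2CO3, Bu4NHSO4 (cat.), MeCN/CH2(OMe)2/aqueous Na2B4O7 buffer, 0 °C
Reagents that add atoms: potassium peroxymonosulfate, [K+].[O-]S(=O)(=O)OO
Why: In the Shi epoxidation the chiral dioxirane formed from the fructose-derived ketone attacks only the electron-rich trisubstituted C10=C11 alkene (the angelate alkenes are electron-poor and the C7 methylene is 1,1-disubstituted and deactivated by the allylic acyloxy group) and, through the spiro transition state, should deliver oxygen to the face that gives the (R) configuration at C10.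

**Compound list**

1 | 4-methoxy-6-methyl-2H-pyran-2-one (ring carbons C2, C3, C4, C5, C6 become C7, C4, C5, C6, C1) | COC1=CC(=O)OC(C)=C1 | starting material
2 | pent-1-en-3-one (CH2 becomes C3, CH becomes C2) | CCC(=O)C=C | starting material
3 | (1R,4R,7R)-5-methoxy-1-methyl-7-propanoyl-2-oxabicyclo[2.2.2]oct-5-en-3-one (propanoyl syn to the C5=C6 bridge) | O=C1[C@@H]2C[C@@H](C(=O)CC)[C@](C)(O1)C=C2OC | intermediate
4 | methoxy epoxide of 3 (oxirane on C5–C6, oxygen on the lactone-bridge face; formed in the flask) | O=C1[C@@H]2C[C@@H](C(=O)CC)[C@](C)(O1)[C@@H]3O[C@]23OC | intermediate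
5 | α-hydroxy ketone (bridged lactone; C5 ketone; C6–OH syn to the lactone bridge; C2 propanoyl endo) | O=C1[C@@H]2C[C@@H](C(=O)CC)[C@](C)(O1)[C@H](O)C2=O | intermediate
6 | trans-5,6-diol (bridged lactone; C6–OH syn, C5–OH anti to the lactone bridge; C2 propanoyl endo) | O=C1[C@@H]2C[C@@H](C(=O)CC)[C@](C)(O1)[C@H](O)[C@H]2O | intermediate
7 | C2 propanoate of the bridged lactone diol (propanoyloxy anti to the lactone bridge) | O=C1[C@@H]2C[C@@H](OC(=O)CC)[C@](C)(O1)[C@H](O)[C@H]2O | intermediate
8 | bis(triethylsilyl) ether of 7 | O=C1[C@@H]2C[C@@H](OC(=O)CC)[C@](C)(O1)[C@H](O[Si](CC)(CC)CC)[C@H]2O[Si](CC)(CC)CC | intermediate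
9 | Weinreb amide diol (C1–OH cis to C7; C2–OH trans to C1–OH; C5–OSiEt3 trans to C7; C6–OSiEt3 cis to C1–OH) | CON(C)C(=O)[C@@H]1C[C@@H](O)[C@](C)(O)[C@H](O[Si](CC)(CC)CC)[C@H]1O[Si](CC)(CC)CC | intermediate
10 | C2 mesylate of 9 (formed in the flask) | CON(C)C(=O)[C@@H]1C[C@@H](OS(C)(=O)=O)[C@](C)(O)[C@H](O[Si](CC)(CC)CC)[C@H]1O[Si](CC)(CC)CC | intermediate
11 | epoxy Weinreb amide (1,2-epoxide cis to C7 and to C6–O; ring configuration as in 23) | CON(C)C(=O)[C@@H]1C[C@@H]2O[C@]2(C)[C@H](O[Si](CC)(CC)CC)[C@H]1O[Si](CC)(CC)CC | intermediate
12 | methyl ketone (acetyl on C4; ring as in 11) | CC(=O)[C@@H]1C[C@@H]2O[C@]2(C)[C@H](O[Si](CC)(CC)CC)[C@H]1O[Si](CC)(CC)CC | intermediate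
13 | alkenyl triflate (1-(trifluoromethylsulfonyloxy)ethenyl on C4; ring as in 11) | C=C(OS(=O)(=O)C(F)(F)F)[C@@H]1C[C@@H]2O[C@]2(C)[C@H](O[Si](CC)(CC)CC)[C@H]1O[Si](CC)(CC)CC | intermediate
14 | 4-methylpent-3-en-1-ol | CC(C)=CCCO | starting material
15 | 4-methylpent-3-enal | CC(C)=CCC=O | intermediate
16 | (8S)-allylic alcohol (ring as in 11) | C=C([C@H](CC=C(C)C)O)[C@@H]1C[C@@H]2O[C@]2(C)[C@H](O[Si](CC)(CC)CC)[C@H]1O[Si](CC)(CC)CC | intermediate
17 | angelic acid, (Z)-2-methylbut-2-enoic acid | C/C=C(/C)C(=O)O | starting material
18 | (Z)-2-methylbut-2-enoic 2,4,6-trichlorobenzoic anhydride (formed in the flask) | C/C=C(/C)C(=O)OC(=O)c1c(Cl)cc(Cl)cc1Cl | intermediate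
19 | C8 angelate bis(triethylsilyl) ether (ring as in 11) | C=C([C@H](CC=C(C)C)OC(=O)/C(C)=C\C)[C@@H]1C[C@@H]2O[C@]2(C)[C@H](O[Si](CC)(CC)CC)[C@H]1O[Si](CC)(CC)CC | intermediate
20 | C8 angelate 5,6-diol (C5–OH trans to C7, C6–OH cis to the ring epoxide) | C=C([C@H](CC=C(C)C)OC(=O)/C(C)=C\C)[C@@H]1C[C@@H]2O[C@]2(C)[C@H](O)[C@H]1O | intermediate
21 | angelic anhydride, (Z)-2-methylbut-2-enoic anhydride | C/C=C(/C)C(=O)OC(=O)/C(C)=C\C | starting material
22 | tris-angelate with C10=C11 alkene (10,11-deoxy target) | C=C([C@H](CC=C(C)C)OC(=O)/C(C)=C\C)[C@@H]1C[C@@H]2O[C@]2(C)[C@H](OC(=O)/C(C)=C\C)[C@H]1OC(=O)/C(C)=C\C | intermediate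
23 | (1S,2R,3S,4S,6S)-4-[(3S)-4-[(2R)-3,3-dimethyloxiran-2-yl]-3-{[(2Z)-2-methylbut-2-enoyl]oxy}but-1-en-2-yl]-1-methyl-7-oxabicyclo[4.1.0]heptane-2,3-diyl bis[(2Z)-2-methylbut-2-enoate] | C=C([C@H](C[C@H]1OC1(C)C)OC(=O)/C(C)=C\C)[C@@H]1C[C@@H]2O[C@]2(C)[C@H](OC(=O)/C(C)=C\C)[C@H]1OC(=O)/C(C)=C\C | target

**Totals and risks**

Total step count: 15. Longest linear sequence: 14 steps (steps 1–9 and 11–15; step 10 is a one-step branch).

Steps most likely to fail:

1. Step 1 (labelled step). The aromatic pyrone may react too slowly with the iminium ion; the reaction may divert to conjugate addition at C4 followed by rearomatisation; the enol ether may be hydrolysed by the acid co-catalyst; or the facial selectivity may be poor or of the wrong sense. The fallback uses known chemistry and sets out from 1 and 2: the uncatalysed cycloaddition is run neat or in CH2Cl2 under high pressure (about 12 kbar, rt), a known way to take 2-pyrones and vinyl ketones to the bridged lactone without loss of CO2. It should give the endo adduct as a racemate, in which 3 is accompanied by its mirror image, the (1S,4S,7S)-lactone F1. F1 is removed by preparative chromatography on a chiral stationary phase, and the route is rejoined at 3.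

2. Step 11. Facial selectivity at C8 may be poor because the ligand has to override a hindered, branched alkenylchromium reagent, and the aldehyde may isomerise into conjugation. The fallback sets out from 13 and 15: the coupling is run without chiral ligand (CrCl2, NiCl2 cat., DMF, rt) and should give 16 mixed with its C8 epimer, the (8R)-allylic alcohol F2. The mixture is oxidised with Dess–Martin periodinane to the α-methylene ketone F3, which is reduced with (R)-2-methyl-CBS-oxazaborolidine and BH3·SMe2 (Corey–Bakshi–Shibata reduction, the alkenyl group acting as the large substituent). This should return the (8S)-alcohol 16, where the route is rejoined.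

3. Step 14. Acylation of the hindered C6 alkoxide next to the quaternary C1 may be incomplete, the strong base may isomerise an angelate to the (E) ester through its dienolate, and an acyl group may migrate between the neighbouring oxygens before the second acylation. The fallback sets out from 20 and builds the two (Z)-alkenes on the esters instead of transferring them. The diol is esterified with 2-[bis(2,2,2-trifluoroethoxy)phosphoryl]propanoic acid (EDC·HCl, DMAP, CH2Cl2, rt) to the bis(phosphonopropanoate) F4, a mixture of epimers at the two phosphonate-bearing carbons. Still–Gennari olefination with acetaldehyde (KN(SiMe3)2, 18-crown-6, THF, −78 °C) then forms the two (Z)-2-methylbut-2-enoates and comes back to the route at 22.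

**Further compounds**

F1 | step 1 | (1S,4S,7S)-5-methoxy-1-methyl-7-propanoyl-2-oxabicyclo[2.2.2]oct-5-en-3-one (mirror image of 3) | O=C1[C@H]2C[C@H](C(=O)CC)[C@@](C)(O1)C=C2OC
F2 | step 11 | (8R)-allylic alcohol, C8 epimer of 16 | C=C([C@@H](CC=C(C)C)O)[C@@H]1C[C@@H]2O[C@]2(C)[C@H](O[Si](CC)(CC)CC)[C@H]1O[Si](CC)(CC)CC
F3 | step 11 | α-methylene ketone (C8 ketone; ring as in 11) | C=C(C(=O)CC=C(C)C)[C@@H]1C[C@@H]2O[C@]2(C)[C@H](O[Si](CC)(CC)CC)[C@H]1O[Si](CC)(CC)CC
F4 | step 14 | C5,C6-bis{2-[bis(2,2,2-trifluoroethoxy)phosphoryl]propanoate} of 20 | C=C([C@H](CC=C(C)C)OC(=O)/C(C)=C\C)[C@@H]1C[C@@H]2O[C@]2(C)[C@H](OC(=O)C(C)P(=O)(OCC(F)(F)F)OCC(F)(F)F)[C@H]1OC(=O)C(C)P(=O)(OCC(F)(F)F)OCC(F)(F)F
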